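The pitfall in the green flask is to ask how fast product forms, when the decision at 8.0 d hangs on what each product costs in coupling partner.

all flasks: substrate 0.020 M

|  | coupling partner | temperature | remark | time |
|---|---|---|---|---|
| green | 0.014 M | 25 °C | the very flask that is asked about, followed so far |  |
| amber | 0.014 M | 10 °C | run made earlier |  |
| flask | 0.0140 M | 25 °C |  | 8.0 d |

- green (time / d: product / %, substrate / %): 0.333: 31, 71; 0.833: 36, 64; 1.67: 37, 60; 2.50: 39, 60; 4.00: 42, 60; 5.00: 45, 57
- amber (time / d: product / %, substrate / %): 0.625: 7, 91; 1.67: 16, 80; 4.00: 35, 65; 5.00: 37, 59; 8.00: 39, 57; 10.0: 46, 54

(scatter of a reading: 2 percentage points)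

- removed product is counted in
- the analysis behind the earlier runs scatters by 2 percentage points, standard deviation
- additions bring no volume worth counting

- Tuesday's: change nothing and wait 15 d more
- Sunday's: at 8.0 d raise the temperature by 20 K, then wait 15 d
- Wednesday's: at 8.0 d take out 90% of the product then present, then wait 15 d
- Saturday's: at 8.0 d add coupling partner, 50.0% of the amount charged, then wait 15 d

- product, in percent of the substrate first charged, at 8.0 d
- the remedy with the largest gain of product, or "none" below 2 percentage points (Tuesday's / Sunday's / Wednesday's / Saturday's / none)
- product present, with what was taken out counted in, in percent of the substrate first charged, after Tuesday's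
- product present, with what was taken out counted in, in percent of the substrate first charged, after Saturday's

1. The green run reaches 36% by 0.833 d, then gains 9 percentage points up to 5.00 d. The amber run, at 10 °C, reaches 35% by 4.00 d, so cooling moves the kink later, while its height stays within the scatter of 2 points.

2. The green charge holds 0.700 of coupling partner per substrate. Dividing by the height of the kink gives 1.94 for the partner price, the coupling partner charged per product made at the kink. This is a reading, near two, and we take coupling partner for the limiting reagent.

3. Saturday's puts in 50.0% of the partner charge, which at this price buys product worth 18.0% of the substrate charged.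

4. Waiting is harder to judge. Between 1.67 d and 5.00 d the green product rises 8 points, but the green substrate falls 3 points. We put no number on that creep, and we would add partner.

5. The forecast gives 50% (range 47% to 54%) at 8.0 d, 72% after Tuesday's and 82% after Saturday's, and it picks Saturday's. It does put a number on the creep, treating it as “first order in substrate”.

6. The green flask gives 43.4% at 8.0 d, 47.4% after Tuesday's and 63.7% after Saturday's, and the best remedy is Saturday's. The gains are 4 points, 3.9 points, 4 points and 20 points, in the order of the options.

    coupling partner + intermediate → product (k = 610 M⁻¹ h⁻¹, Ea = 46.0 kJ mol⁻¹)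
    coupling partner ⇌ dormant form (K = 0.570, k = 0.00420 h⁻¹, Ea = 108 kJ mol⁻¹, ΔH = −27.0 kJ mol⁻¹)
    substrate ⇌ intermediate + leaving ligand (K = 2.30 × 10⁻⁵ M, k = 0.0460 h⁻¹, Ea = 105 kJ mol⁻¹, ΔH = −44.0 kJ mol⁻¹)
    coupling partner + leaving ligand ⇌ idle adduct, settled at all times (K = 17000 M⁻¹, ΔH = 6.00 kJ mol⁻¹)
    (constants at 25 °C)

The shrinking supply of coupling partner holds the green flask at 43.4%; the run without it reaches >99.9%, and at 8.00 d the flask has 0.592% of its partner free. The scheme spends one coupling partner per product, and at 0.800 d the green flask holds 0.00622 M of idle adduct beside 0.00723 M of product. On this flask the price reckons 18.0% for Saturday's, which brought 20 points, against 4 points for Tuesday's wait without added partner. For the neighbour charged with 0.024 M of coupling partner the price reckons 61.7%, and at 8.0 d that neighbour stands at 67.5%.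

The numbers in the tables come from a simulation with made-up constants; the scatter is artificial.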